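**Strategy.** Number the ring C1 (carbinol carbon bearing CH2OBz), C2 (OAc), C3 (OBz), C4=C5, C6 (OAc). The tertiary oxygen on C1 and the alkene carbon C4 are read as the two ends of a former furan oxygen bridge. A thermal Diels–Alder reaction of furfuryl benzoate with vinylene carbonate therefore forms C1–C2 and C3–C4 in one operation and delivers the cis C2/C3 oxygens exo on a 7-oxanorbornene. Rhodium-catalysed SN2' opening of the bridge with acetate then shifts the alkene to C4=C5, sets the C6 acetate trans to the C1 hydroxyl and selects one enantiomer; Mitsunobu inversion at allylic C3 with benzoic acid and acetylation at C2 complete the target.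

Key step: step 2

Remark on the chemistry: compounds 5 and 6 are racemic, and their SMILES show the enantiomer that step 4 carries forward. The absolute configuration is assumed to be secured in step 4 by a chiral rhodium catalyst acting as a kinetic resolution; the antipode of the ligand that consumes the drawn enantiomer is to be chosen in a test run. The cyclohexene numbering given above is used throughout; for the bicycles, C1 is the substituted bridgehead and C2/C3 carry the oxygens.

**Step 1**
Reactants: 1 furfuryl alcohol; 2 benzoyl chloride
Product: 3 furfuryl benzoate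
Conditions: BzCl, Et3N, DMAP (cat.), CH2Cl2, 0 °C to rt
Reagents that add atoms: benzoyl chloride, O=C(Cl)c1ccccc1
Why: Nucleophilic acyl substitution at a primary alcohol under basic, acid-free conditions that the acid-sensitive furan should tolerate.

**Step 2**
Reactants: 3 furfuryl benzoate; 4 vinylene carbonate
Product: 5 exo cyclic carbonate of 1-(benzoyloxymethyl)-7-oxabicyclo[2.2.1]hept-5-ene-2,3-diol (racemic)
Conditions: 4 (5 equiv, neat), BHT (cat.), sealed tube, 125 °C; chromatography, endo isomer returned to the reaction
Reagents that add atoms: vinylene carbonate, O=C1OC=CO1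
Why: Concerted, suprafacial thermal [4+2] cycloaddition of the furan diene of 3 (its C2 and C5) to the C=C of 4, the closest known reaction being the classical furan–vinylene carbonate Diels–Alder route to cyclitols. The six-membered carbocycle is closed by cycloaddition (both σ bonds in one pericyclic event, no ionic ring closure), and the furan oxygen becomes the C1–O–C4 bridge of a 7-oxabicyclo[2.2.1]heptene. The cis relation of the oxygens on C2 and C3 follows from the ring-locked Z alkene of 4, the relation of C1 to C4 from the bridge, and the exo position of the carbonate from thermodynamic control, since furan cycloadditions are reversible at this temperature. The step needs exo over endo selectivity; it should be secured by equilibration, chromatographic separation and recycling of the endo isomer through cycloreversion, while regiochemistry is no issue because 4 is symmetrical. The absolute configuration is not set here and is selected in step 4.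

**Step 3**
Reactants: 5 exo cyclic carbonate (racemic)
Product: 6 [(1S,2S,3R,4S)-2,3-dihydroxy-7-oxabicyclo[2.2.1]hept-5-en-1-yl]methyl benzoate (2,3-exo,exo-diol, racemic)
Conditions: K2CO3 (0.2 equiv), MeOH, −10 to 0 °C, AcOH quench on consumption of 5
Reagents that add atoms: none
Why: Base-catalysed methanolysis (transesterification) should open the strained five-membered cyclic carbonate well before the hindered neopentyl-type primary benzoate, and no stereocentre is touched.

**Step 4**
Reactants: 6 exo,exo-diol (racemic); 7 acetic acid
Product: 8 [(1S,2S,3S,6S)-6-acetoxy-1,2,3-trihydroxycyclohex-4-en-1-yl]methyl benzoate (single enantiomer)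
Conditions: [Rh(cod)Cl]2 (2.5 mol%), Josiphos ligand PPF-P(t-Bu)2 (6 mol%, one antipode), AcOH/Et3N (5 equiv each), THF, reflux, stopped near half conversion
Reagents that add atoms: acetic acid, CC(=O)O
Why: Rhodium-catalysed SN2' ring opening of an oxabicyclic alkene by a carboxylate: monovalent rhodium inserts from the exo face into the bridgehead C4–O bond (the quaternary C1–O bond is not ionised), acetate attacks the allyl terminus C6 on the endo face anti to rhodium so that the C6 acetate is trans to the retained C1 hydroxyl, and the chiral ligand should ionise C4–O fast only in the (1S,2S,3R,4S)-enantiomer (kinetic resolution), leaving the other enantiomer of 6 behind.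

**Step 5**
Reactants: 8 triol acetate; 9 benzoic acid
Product: 10 [(1S,2S,3R,6S)-6-acetoxy-3-(benzoyloxy)-1,2-dihydroxycyclohex-4-en-1-yl]methyl benzoate
Conditions: PPh3 (1.5 equiv), DIAD (1.5 equiv), PhCO2H (1.5 equiv), THF, 0 °C to rt
Reagents that add atoms: benzoic acid, O=C(O)c1ccccc1
Why: Mitsunobu esterification with SN2 inversion at the allylic C3 carbinol, the only hydroxyl that is both unhindered and activated (C2–OH is neopentyl-like beside quaternary C1, C1–OH is tertiary), which converts the cis-2,3-diol into the trans 3-benzoate.

**Step 6**
Reactants: 10 diol; 11 acetic anhydride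
Product: 12 [(1R,2S,3R,6S)-2,6-diacetoxy-3-(benzoyloxy)-1-hydroxycyclohex-4-en-1-yl]methyl benzoate (target)
Conditions: Ac2O, pyridine, rt
Reagents that add atoms: acetic anhydride, CC(=O)OC(C)=O
Why: Acylation of the one remaining secondary hydroxyl (C2); the tertiary C1 hydroxyl should not be acetylated without DMAP or heat, and no stereocentre is affected.

**Compound list**
1 | furfuryl alcohol (furan-2-ylmethanol) | OCc1ccco1 | starting material
2 | benzoyl chloride | O=C(Cl)c1ccccc1 | starting material
3 | furfuryl benzoate (furan-2-ylmethyl benzoate) | O=C(OCc1ccco1)c1ccccc1 | intermediate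
4 | vinylene carbonate (1,3-dioxol-2-one) | O=C1OC=CO1 | starting material
5 | 2,3-exo cyclic carbonate of [(1S,2S,3R,4S)-2,3-dihydroxy-7-oxabicyclo[2.2.1]hept-5-en-1-yl]methyl benzoate, racemic (enantiomer carried forward is drawn) | O=C(OC[C@@]12O[C@@H](C=C1)[C@@H]3OC(=O)O[C@H]23)c1ccccc1 | intermediate
6 | [(1S,2S,3R,4S)-2,3-dihydroxy-7-oxabicyclo[2.2.1]hept-5-en-1-yl]methyl benzoate, both hydroxyls exo (cis to the oxygen bridge), racemic (enantiomer carried forward is drawn) | O=C(OC[C@@]12O[C@@H](C=C1)[C@H](O)[C@@H]2O)c1ccccc1 | intermediate
7 | acetic acid | CC(=O)O | starting material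
8 | [(1S,2S,3S,6S)-6-acetoxy-1,2,3-trihydroxycyclohex-4-en-1-yl]methyl benzoate (1-, 2- and 3-OH all cis; 6-OAc trans to 1-OH) | CC(=O)O[C@H]1C=C[C@H](O)[C@H](O)[C@@]1(O)COC(=O)c1ccccc1 | intermediate
9 | benzoic acid | O=C(O)c1ccccc1 | starting material
10 | [(1S,2S,3R,6S)-6-acetoxy-3-(benzoyloxy)-1,2-dihydroxycyclohex-4-en-1-yl]methyl benzoate (3-OBz now trans to 2-OH) | CC(=O)O[C@H]1C=C[C@@H](OC(=O)c2ccccc2)[C@H](O)[C@@]1(O)COC(=O)c1ccccc1 | intermediate
11 | acetic anhydride | CC(=O)OC(C)=O | starting material
12 | [(1R,2S,3R,6S)-2,6-diacetoxy-3-(benzoyloxy)-1-hydroxycyclohex-4-en-1-yl]methyl benzoate (CNP0221209.1) | CC(=O)O[C@H]1C=C[C@@H](OC(=O)c2ccccc2)[C@H](OC(C)=O)[C@@]1(O)COC(=O)c1ccccc1 | target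

**Total step count:** 6. **Longest linear sequence:** 6 steps (from furfuryl alcohol).

**Steps most likely to fail**

Step 4. The bridgehead C–O bond of a bicycle without a fused arene may ionise slowly; the allyl-rhodium intermediate may drift to β-hydride elimination or aromatisation; the free exo-diol may bind the metal; and the catalyst may not discriminate the enantiomers well enough. Fallback, setting out from 6 and coming back at 8: 6 is converted into its acetonide F1 (2,2-dimethoxypropane, PPTS, acetone), whose enantiomers are separated by preparative chromatography on a chiral stationary phase. The (1S,2S,3R,4S)-series acetonide F1 is then opened with 4-methoxybenzyl alcohol, an alcohol nucleophile of the kind best documented for oxanorbornenes without a fused arene ([Rh(cod)Cl]2, dppf, THF, 80 °C), to give the 6-O-(4-methoxybenzyl) ether F2. DDQ (CH2Cl2/H2O) should give the C6 alcohol F3, Ac2O/pyridine the C6 acetate F4, and 80% aqueous AcOH removes the acetonide to give 8.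

Step 2. The equilibrium of a reversible furan cycloaddition with an unactivated dienophile may give low conversion and an unfavourable exo/endo distribution, and the dienophile may polymerise on long heating. Fallback, setting out from 3 and coming back at 6: 3 is combined with (E)-1,2-bis(phenylsulfonyl)ethylene, a far more reactive acetylene equivalent (toluene, 80 °C), to give the trans bis-sulfone adduct F5. Na(Hg), NaH2PO4, MeOH, −20 °C removes both sulfonyl groups to give the 7-oxanorbornadiene F6. OsO4 (cat.), NMO (1 equiv), acetone/H2O, 0 °C should dihydroxylate one double bond from the exo face to give racemic 6; the two double bonds of F6 are mirror-related, so either gives the same racemate.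

Step 5. Site selectivity among three hydroxyls may be lost through cyclic phosphorane formation, and the allylic oxyphosphonium may react by SN2' transposition or eliminate toward an arene. Fallback, setting out from 8 and coming back at 10: selective sulfonylation of the allylic C3 hydroxyl (MsCl, Et3N, CH2Cl2, −40 °C) gives the 3-O-mesylate F7, which is displaced with inversion by PhCO2Cs (18-crown-6, toluene, 50 °C) to give 10.

**Further compounds**
F1 | step 4 | acetonide (2,3-O-isopropylidene derivative) of 6, (1S,2S,3R,4S)-series enantiomer after chiral chromatography | O=C(OC[C@@]12O[C@@H](C=C1)[C@@H]3OC(C)(C)O[C@H]23)c1ccccc1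
F2 | step 4 | 2,3-O-isopropylidene-6-O-(4-methoxybenzyl) analogue of 8 (6-ether trans to 1-OH) | COc1ccc(CO[C@H]2C=C[C@@H]3OC(C)(C)O[C@@H]3[C@@]2(O)COC(=O)c2ccccc2)cc1
F3 | step 4 | 2,3-O-isopropylidene analogue of 8 with free 6-OH | O[C@H]1C=C[C@@H]2OC(C)(C)O[C@@H]2[C@@]1(O)COC(=O)c1ccccc1
F4 | step 4 | 2,3-O-isopropylidene derivative of 8 (6-acetate) | CC(=O)O[C@H]1C=C[C@@H]2OC(C)(C)O[C@@H]2[C@@]1(O)COC(=O)c1ccccc1
F5 | step 2 | [2-exo,3-endo-bis(phenylsulfonyl)-7-oxabicyclo[2.2.1]hept-5-en-1-yl]methyl benzoate, racemic, one of two trans diastereomers drawn (both converge on F6) | O=C(OC[C@@]12O[C@@H](C=C1)[C@@H](S(=O)(=O)c1ccccc1)[C@@H]2S(=O)(=O)c1ccccc1)c1ccccc1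
F6 | step 2 | (7-oxabicyclo[2.2.1]hepta-2,5-dien-1-yl)methyl benzoate (achiral) | O=C(OCC12C=CC(C=C1)O2)c1ccccc1
F7 | step 5 | 3-O-methanesulfonate of 8 | CC(=O)O[C@H]1C=C[C@H](OS(C)(=O)=O)[C@H](O)[C@@]1(O)COC(=O)c1ccccc1
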